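**Retrosynthetic overview**

1. Target 30 ⇐ ring-closing metathesis (butenolide, C13=C14) and O-acetylation ⇐ (11R)-alcohol 28 ⇐ Felkin–Anh hydride reduction of C11 ketone 27 ⇐ indium Barbier addition of allyl 2-(bromomethyl)acrylate 24 to albicanal 21 (C11–C12).
2. 21 ⇐ ester 19 ⇐ palladium/formate removal of the allylic C7 oxygen of hydroxy ester 16, which is resolved on the way as its (1S)-camphanate 18.
3. 16 ⇐ acyclic, achiral enal/ene-yne ester 14 by a SmI2 reductive (3+3) annulation: ring A first (C5–C10, 6-exo-trig), then ring B (C7–C8, 6-exo-dig); no ring exists before this step.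
4. 14 ⇐ 2,2-dimethylpent-4-enal 1 (C1–C5), Wittig salt 2 (C6, C7), methyl but-2-ynoate 7 (C9, C10, C11, C20) and an ethynyl unit 12 (C8, C17), joined by hydroboration–iodination, syn-carbocupration/iodination and Negishi coupling.
5. Enabling feature (labdane numbering): ring B consists of two three-carbon halves, C5–C6–C7 (two plain CH2 groups, C7 allylic to C8=C17) and C8–C9–C10 (C9 bears the C11 oxygen function, C8 the exocyclic C17 methylene). An enal C5=C6–C7=O can therefore act as a 1,3-diyl equivalent towards the ene-yne ester C10=C9(CO2Me)–C8≡C17, and the C7 oxygen left behind is removable as an allylic leaving group.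

Key step: step 6

Remark 1: labdane numbering is used for atoms throughout (decalin C1–C10, C17 = exocyclic methylene carbon on C8, C20 = methyl on C10, C11–C16 = side chain); 15 and 16 are racemates whose SMILES show the enantiomer carried on after step 7.
Remark 2 (assumption): additions to the C11 carbonyl are taken to follow the Felkin–Anh model with the quaternary C10 as the large group, which predicts 11S for carbon addition (step 12) and 11R for hydride addition (step 14).

**Route**

Step 1
Reactants: 1 2,2-dimethylpent-4-enal; 2 (1,3-dioxolan-2-ylmethyl)triphenylphosphonium bromide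
Product: 4 2-[(1Z)-3,3-dimethylhexa-1,5-dien-1-yl]-1,3-dioxolane, via phosphonium ylide 3 (not isolated)
Conditions: 2, t-BuOK, THF, 0 °C; then 1, 0 °C → rt
Reagents that add atoms: phosphonium salt 2, [Br-].C1COC(C[P+](c2ccccc2)(c2ccccc2)c2ccccc2)O1
Why: Wittig olefination of a non-enolisable aldehyde with a non-stabilised ylide should give mainly the Z alkene; the geometry is corrected in step 5, so both isomers can be carried on.

Step 2
Reactants: 4 2-[(1Z)-3,3-dimethylhexa-1,5-dien-1-yl]-1,3-dioxolane
Product: 6 2-[(1Z)-6-iodo-3,3-dimethylhex-1-en-1-yl]-1,3-dioxolane, via B-alkyl-9-borabicyclononane 5 (not isolated)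
Conditions: 9-BBN, THF, 0 °C → rt; then NaOMe, MeOH, I2, 0 °C
Reagents that add atoms: iodine, [I][I]
Why: 9-BBN hydroborates the monosubstituted alkene anti-Markovnikov in preference to the hindered 1,2-disubstituted alkenyl acetal, and base-induced iodinolysis of the primary B–C bond should give the primary iodide.

Step 3
Reactants: 6 2-[(1Z)-6-iodo-3,3-dimethylhex-1-en-1-yl]-1,3-dioxolane; 7 methyl but-2-ynoate
Product: 11 methyl (2Z,8Z)-9-(1,3-dioxolan-2-yl)-2-iodo-3,7,7-trimethylnona-2,8-dienoate, via Grignard reagent 8 (not isolated), via alkylcopper 9 (not isolated), via alkenylcopper 10 (not isolated)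
Conditions: Mg, THF, rt; CuBr·SMe2, −40 °C; 7, −78 °C; then I2, THF, −78 → 0 °C
Reagents that add atoms: methyl but-2-ynoate 7, CC#CC(=O)OC; iodine, [I][I]
Why: syn-carbocupration of the ynoate places C1 on C10 and copper on C9 on the same side, and iodinolysis of the alkenylcopper with retention should give the Z α-iodo enoate; the C9=C10 geometry is not critical because both carbons lose it in step 6.

Step 4
Reactants: 11 methyl (2Z,8Z)-9-(1,3-dioxolan-2-yl)-2-iodo-3,7,7-trimethylnona-2,8-dienoate; 12 ethynylmagnesium bromide
Product: 13 methyl (2E,8Z)-9-(1,3-dioxolan-2-yl)-2-ethynyl-3,7,7-trimethylnona-2,8-dienoate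
Conditions: 12, ZnBr2, THF, 0 °C (gives HC≡CZnBr); then 11, Pd(PPh3)4 (5 mol %), THF, rt
Reagents that add atoms: ethynylmagnesium bromide 12, C#C[Mg]Br
Why: Negishi coupling of an alkynylzinc halide with the α-iodo enoate should install the C8≡C17 unit on C9 with retention of alkene geometry and leave the alkyne terminal.

Step 5
Reactants: 13 methyl (2E,8Z)-9-(1,3-dioxolan-2-yl)-2-ethynyl-3,7,7-trimethylnona-2,8-dienoate
Product: 14 methyl (2E,8E)-2-ethynyl-3,7,7-trimethyl-10-oxodeca-2,8-dienoate
Conditions: TsOH·H2O (cat.), acetone/H2O, 50 °C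
Reagents that add atoms: water, O
Why: acid hydrolysis of the dioxolane frees the enal, and the acid should equilibrate the conjugated C5=C6 alkene to the E isomer.

Step 6
Reactants: 14 methyl (2E,8E)-2-ethynyl-3,7,7-trimethyl-10-oxodeca-2,8-dienoate
Product: 16 racemic methyl (1R*,3S*,4aS*,8aS*)-3-hydroxy-5,5,8a-trimethyl-2-methylidenedecahydronaphthalene-1-carboxylate, via monocyclic aldehyde 15 (not isolated)
Conditions: SmI2 (5 equiv), HMPA, THF, −78 °C, slow addition of 14 (5 mM final); then t-BuOH (6 equiv), −78 → 0 °C
Reagents that add atoms: none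
Why: Proposed new method: SmI2 should reduce the enal to a samarium-bound allyl radical anion whose β-carbon C5 adds to C10 of the ene-yne ester (6-exo-trig, ring A), a second electron gives the samarium ester enolate, and t-BuOH then frees the saturated aldehyde 15, whose samarium ketyl carbon C7 adds to C8 of the alkyne (6-exo-dig, ring B) before the C17 vinyl radical is reduced and protonated, so that one enal acts as a C5/C7 1,3-diyl equivalent. The closest known reaction types are the SmI2 or cathodic reductive β,β-coupling of two tethered Michael acceptors and the SmI2/HMPA ketyl–alkyne cyclisation, which are here run in sequence on the same carbonyl group. C5 and C10 should be set in a chair-like transition state with the C6 arm and the C9 alkylidene carbon equatorial and the smaller C20 methyl axial, which gives the trans relation of H-5 and CH3-20. C9 should be set by protonation of the exocyclic samarium enolate on the face away from the C5 arm (minimised allylic strain, H-9 anti to CH3-20), and C7 by the equatorial samarium alkoxide in the ring B chair, its configuration being erased again in step 8. The step needs reaction at the β-carbon before the carbonyl carbon and cyclisation before simple reduction or pinacol dimerisation; the conjugated enal, the doubly activated acceptor, high dilution and the late addition of the proton source are meant to secure this, and the product is racemic because 14 is achiral.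

Step 7
Reactants: 16 racemic methyl (1R*,3S*,4aS*,8aS*)-3-hydroxy-5,5,8a-trimethyl-2-methylidenedecahydronaphthalene-1-carboxylate; 17 (1S)-(−)-camphanic chloride
Product: 18 methyl (1R,3S,4aS,8aS)-5,5,8a-trimethyl-2-methylidene-3-{[(1S,4R)-4,7,7-trimethyl-3-oxo-2-oxabicyclo[2.2.1]heptane-1-carbonyl]oxy}decahydronaphthalene-1-carboxylate
Conditions: Et3N, DMAP (cat.), CH2Cl2, 0 °C → rt; the diastereomeric camphanate formed from the (1S,3R,4aR,8aR) enantiomer of 16 is removed by chromatography or crystallisation
Reagents that add atoms: (1S)-(−)-camphanic chloride 17, CC1(C)[C@@]2(C)CC[C@@]1(OC2=O)C(Cl)=O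
Why: acylation of the secondary allylic alcohol with an enantiopure acid chloride turns the racemate into two diastereomeric esters (18 and the ester of the mirror-image alcohol) that should be separable, and the ester is at the same time the allylic leaving group needed in step 8.

Step 8
Reactants: 18 methyl (1R,3S,4aS,8aS)-3-camphanoyloxy-5,5,8a-trimethyl-2-methylidenedecahydronaphthalene-1-carboxylate
Product: 19 methyl (1S,4aS,8aS)-5,5,8a-trimethyl-2-methylidenedecahydronaphthalene-1-carboxylate
Conditions: Pd(OAc)2 (5 mol %), PBu3 (20 mol %), HCO2H, Et3N, 1,4-dioxane, 80 °C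
Reagents that add atoms: none
Why: palladium-catalysed formate hydrogenolysis of the Tsuji–Trost type: ionisation gives the π-allyl complex C7–C8–C17 and hydride transfer from the palladium formate to the more substituted terminus C7 should leave the 1,1-disubstituted C8=C17 alkene; no stereocentre other than C7 is touched (the C9 descriptor changes from R to S only because C7 loses its oxygen).

Step 9
Reactants: 19 methyl (1S,4aS,8aS)-5,5,8a-trimethyl-2-methylidenedecahydronaphthalene-1-carboxylate
Product: 20 albicanol [(1S,4aS,8aS)-5,5,8a-trimethyl-2-methylidenedecahydronaphthalen-1-yl]methanol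
Conditions: i-Bu2AlH (2.5 equiv), CH2Cl2, −78 → 0 °C
Reagents that add atoms: none
Why: ester reduction by the aluminium hydride under non-basic conditions should leave C9 and the C8=C17 alkene untouched.

Step 10
Reactants: 20 albicanol
Product: 21 albicanal [(1S,4aS,8aS)-5,5,8a-trimethyl-2-methylidenedecahydronaphthalene-1-carbaldehyde]
Conditions: Dess–Martin periodinane, CH2Cl2, 0 °C → rt; used crude
Reagents that add atoms: none
Why: Dess–Martin oxidation under near-neutral conditions should avoid epimerisation at C9 and migration of the C8=C17 alkene into conjugation.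

Step 11
Reactants: 22 2-(bromomethyl)acrylic acid; 23 allyl alcohol
Product: 24 allyl 2-(bromomethyl)acrylate
Conditions: TsOH·H2O (cat.), toluene, reflux, Dean–Stark trap
Reagents that add atoms: allyl alcohol 23, C=CCO
Why: acid-catalysed Fischer esterification with azeotropic removal of water; no base is present that could displace the allylic bromide.

Step 12
Reactants: 21 albicanal; 24 allyl 2-(bromomethyl)acrylate
Product: 26 prop-2-enyl (4S)-4-hydroxy-2-methylidene-4-[(1S,4aS,8aS)-5,5,8a-trimethyl-2-methylidenedecahydronaphthalen-1-yl]butanoate, via allylindium reagent 25 (not isolated)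
Conditions: In powder, THF/H2O (1:1), rt
Reagents that add atoms: allyl 2-(bromomethyl)acrylate 24, C=CCOC(=O)C(=C)CBr
Why: Barbier-type 2-(alkoxycarbonyl)allylation under neutral aqueous conditions should form C11–C12 without epimerising the α-stereocentre C9; the Felkin–Anh model predicts mainly the 11S alcohol 26, and any 11R epimer formed beside it (identical with 28) is not separated because both converge in step 13.

Step 13
Reactants: 26 prop-2-enyl (4S)-4-hydroxy-2-methylidene-4-[(1S,4aS,8aS)-5,5,8a-trimethyl-2-methylidenedecahydronaphthalen-1-yl]butanoate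
Product: 27 prop-2-enyl 2-methylidene-4-oxo-4-[(1S,4aS,8aS)-5,5,8a-trimethyl-2-methylidenedecahydronaphthalen-1-yl]butanoate
Conditions: Dess–Martin periodinane, CH2Cl2, 0 °C; used at once without chromatography
Reagents that add atoms: none
Why: neutral oxidation erases the C11 stereocentre so that it can be reset by hydride; immediate use should limit migration of the C13 methylidene into conjugation.

Step 14
Reactants: 27 prop-2-enyl 2-methylidene-4-oxo-4-[(1S,4aS,8aS)-5,5,8a-trimethyl-2-methylidenedecahydronaphthalen-1-yl]butanoate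
Product: 28 prop-2-enyl (4R)-4-hydroxy-2-methylidene-4-[(1S,4aS,8aS)-5,5,8a-trimethyl-2-methylidenedecahydronaphthalen-1-yl]butanoate
Conditions: NaBH4, CeCl3·7H2O, MeOH, −78 °C; neutral work-up
Reagents that add atoms: none
Why: Luche reduction is selective for the ketone over the acrylate; in the Felkin–Anh transition state the quaternary C10 is anti to the incoming hydride, C8 sits next to the carbonyl oxygen and hydride passes H-9, which should give the 11R alcohol (the opposite sense to the carbon addition of step 12).

Step 15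
Reactants: 28 prop-2-enyl (4R)-4-hydroxy-2-methylidene-4-[(1S,4aS,8aS)-5,5,8a-trimethyl-2-methylidenedecahydronaphthalen-1-yl]butanoate
Product: 29 prop-2-enyl (4R)-4-acetoxy-2-methylidene-4-[(1S,4aS,8aS)-5,5,8a-trimethyl-2-methylidenedecahydronaphthalen-1-yl]butanoate
Conditions: Ac2O, pyridine, DMAP (cat.), CH2Cl2, 0 °C → rt
Reagents that add atoms: acetic anhydride, CC(=O)OC(C)=O
Why: acylation of the secondary alcohol with retention installs the C11 acetate and blocks lactonisation of the γ-hydroxy acrylate.

Step 16
Reactants: 29 prop-2-enyl (4R)-4-acetoxy-2-methylidene-4-[(1S,4aS,8aS)-5,5,8a-trimethyl-2-methylidenedecahydronaphthalen-1-yl]butanoate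
Product: 30 (1R)-2-(2-oxo-2,5-dihydrofuran-3-yl)-1-[(1S,4aS,8aS)-5,5,8a-trimethyl-2-methylidenedecahydronaphthalen-1-yl]ethyl acetate (CNP0182424.2)
Conditions: second-generation Grubbs catalyst (5–10 mol %), CH2Cl2 (2 mM), reflux
Reagents that add atoms: none
Why: ring-closing metathesis of the allyl ester with the 1,1-disubstituted acrylate alkene should close the butenolide (C13=C14) with loss of ethene; the hindered exocyclic C8=C17 alkene should not take part and no stereocentre is involved.

**Compound list**

1 | 2,2-dimethylpent-4-enal | C=CCC(C)(C)C=O | starting material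
2 | (1,3-dioxolan-2-ylmethyl)triphenylphosphonium bromide | [Br-].C1COC(C[P+](c2ccccc2)(c2ccccc2)c2ccccc2)O1 | starting material
3 | (1,3-dioxolan-2-ylmethylidene)triphenylphosphorane (not isolated) | C1COC(C=P(c2ccccc2)(c2ccccc2)c2ccccc2)O1 | intermediate
4 | 2-[(1Z)-3,3-dimethylhexa-1,5-dien-1-yl]-1,3-dioxolane | C=CCC(C)(C)/C=C\C1OCCO1 | intermediate
5 | 9-[(5Z)-6-(1,3-dioxolan-2-yl)-4,4-dimethylhex-5-en-1-yl]-9-borabicyclo[3.3.1]nonane (not isolated) | C1CCC2CCCC1B2CCCC(C)(C)/C=C\C1OCCO1 | intermediate
6 | 2-[(1Z)-6-iodo-3,3-dimethylhex-1-en-1-yl]-1,3-dioxolane | ICCCC(C)(C)/C=C\C1OCCO1 | intermediate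
7 | methyl but-2-ynoate | CC#CC(=O)OC | starting material
8 | [(5Z)-6-(1,3-dioxolan-2-yl)-4,4-dimethylhex-5-en-1-yl]magnesium iodide (not isolated) | I[Mg]CCCC(C)(C)/C=C\C1OCCO1 | intermediate
9 | [(5Z)-6-(1,3-dioxolan-2-yl)-4,4-dimethylhex-5-en-1-yl]copper (not isolated) | [Cu]CCCC(C)(C)/C=C\C1OCCO1 | intermediate
10 | methyl (2Z,8Z)-2-cuprio-9-(1,3-dioxolan-2-yl)-3,7,7-trimethylnona-2,8-dienoate (not isolated) | COC(=O)/C([Cu])=C(\C)CCCC(C)(C)/C=C\C1OCCO1 | intermediate
11 | methyl (2Z,8Z)-9-(1,3-dioxolan-2-yl)-2-iodo-3,7,7-trimethylnona-2,8-dienoate | COC(=O)/C(I)=C(\C)CCCC(C)(C)/C=C\C1OCCO1 | intermediate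
12 | ethynylmagnesium bromide | C#C[Mg]Br | starting material
13 | methyl (2E,8Z)-9-(1,3-dioxolan-2-yl)-2-ethynyl-3,7,7-trimethylnona-2,8-dienoate | COC(=O)/C(C#C)=C(\C)CCCC(C)(C)/C=C\C1OCCO1 | intermediate
14 | methyl (2E,8E)-2-ethynyl-3,7,7-trimethyl-10-oxodeca-2,8-dienoate | COC(=O)/C(C#C)=C(\C)CCCC(C)(C)/C=C/C=O | intermediate
15 | racemic methyl (2S*)-2-[(1S*,2S*)-1,3,3-trimethyl-2-(3-oxopropyl)cyclohexyl]but-3-ynoate (not isolated) | C#C[C@H](C(=O)OC)[C@@]1(C)CCCC(C)(C)[C@@H]1CCC=O | intermediate
16 | racemic methyl (1R*,3S*,4aS*,8aS*)-3-hydroxy-5,5,8a-trimethyl-2-methylidenedecahydronaphthalene-1-carboxylate | C=C1[C@@H](O)C[C@H]2C(C)(C)CCC[C@]2(C)[C@H]1C(=O)OC | intermediate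
17 | (1S)-(−)-camphanic chloride | CC1(C)[C@@]2(C)CC[C@@]1(OC2=O)C(Cl)=O | starting material
18 | methyl (1R,3S,4aS,8aS)-5,5,8a-trimethyl-2-methylidene-3-{[(1S,4R)-4,7,7-trimethyl-3-oxo-2-oxabicyclo[2.2.1]heptane-1-carbonyl]oxy}decahydronaphthalene-1-carboxylate | C=C1[C@@H](OC(=O)[C@@]23CC[C@@](C)(C(=O)O2)C3(C)C)C[C@H]2C(C)(C)CCC[C@]2(C)[C@H]1C(=O)OC | intermediate
19 | methyl (1S,4aS,8aS)-5,5,8a-trimethyl-2-methylidenedecahydronaphthalene-1-carboxylate | C=C1CC[C@H]2C(C)(C)CCC[C@]2(C)[C@H]1C(=O)OC | intermediate
20 | albicanol, [(1S,4aS,8aS)-5,5,8a-trimethyl-2-methylidenedecahydronaphthalen-1-yl]methanol | C=C1CC[C@H]2C(C)(C)CCC[C@]2(C)[C@H]1CO | intermediate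
21 | albicanal, (1S,4aS,8aS)-5,5,8a-trimethyl-2-methylidenedecahydronaphthalene-1-carbaldehyde | C=C1CC[C@H]2C(C)(C)CCC[C@]2(C)[C@H]1C=O | intermediate
22 | 2-(bromomethyl)acrylic acid | C=C(CBr)C(=O)O | starting material
23 | allyl alcohol | C=CCO | starting material
24 | allyl 2-(bromomethyl)acrylate | C=CCOC(=O)C(=C)CBr | intermediate
25 | [2-(allyloxycarbonyl)allyl]indium dibromide (not isolated) | C=CCOC(=O)C(=C)C[In](Br)Br | intermediate
26 | prop-2-enyl (4S)-4-hydroxy-2-methylidene-4-[(1S,4aS,8aS)-5,5,8a-trimethyl-2-methylidenedecahydronaphthalen-1-yl]butanoate | C=C1CC[C@H]2C(C)(C)CCC[C@]2(C)[C@H]1[C@H](CC(=C)C(=O)OCC=C)O | intermediate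
27 | prop-2-enyl 2-methylidene-4-oxo-4-[(1S,4aS,8aS)-5,5,8a-trimethyl-2-methylidenedecahydronaphthalen-1-yl]butanoate | C=C1CC[C@H]2C(C)(C)CCC[C@]2(C)[C@H]1C(=O)CC(=C)C(=O)OCC=C | intermediate
28 | prop-2-enyl (4R)-4-hydroxy-2-methylidene-4-[(1S,4aS,8aS)-5,5,8a-trimethyl-2-methylidenedecahydronaphthalen-1-yl]butanoate | C=C1CC[C@H]2C(C)(C)CCC[C@]2(C)[C@H]1[C@@H](CC(=C)C(=O)OCC=C)O | intermediate
29 | prop-2-enyl (4R)-4-acetoxy-2-methylidene-4-[(1S,4aS,8aS)-5,5,8a-trimethyl-2-methylidenedecahydronaphthalen-1-yl]butanoate | C=C1CC[C@H]2C(C)(C)CCC[C@]2(C)[C@H]1[C@@H](CC(=C)C(=O)OCC=C)OC(C)=O | intermediate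
30 | (1R)-2-(2-oxo-2,5-dihydrofuran-3-yl)-1-[(1S,4aS,8aS)-5,5,8a-trimethyl-2-methylidenedecahydronaphthalen-1-yl]ethyl acetate | C=C1CC[C@H]2C(C)(C)CCC[C@]2(C)[C@H]1[C@@H](CC1=CCOC1=O)OC(C)=O | target

**Step count and risks**

Total step count: 16. Longest linear sequence: 15 steps (steps 1–10 and 12–16; step 11 prepares reagent 24).

Steps most likely to fail:

1. Step 6 (proposed new method). Two-electron conjugate reduction or pinacol dimerisation of the enal may outrun the hindered 6-exo closure onto the tetrasubstituted C9=C10 acceptor. Protonation at C9 may occur with low facial selectivity, and the C7 ketyl may be reduced to the alcohol before it closes ring B. The fallback uses known chemistry and makes the two bonds in two operations; it sets out from 14 and comes back at 16. Ring A is closed first by cathodic electrohydrocyclisation of 14 (glassy-carbon cathode, Et4NOTs, MeCN, dimethyl malonate as proton donor), the known reductive β,β-coupling of tethered Michael acceptors, and the monocyclic aldehyde 15 is isolated. Ring B is then closed by nickel-catalysed reductive cyclisation of the ynal (Ni(cod)2, PBu3, Et3SiH, THF), which should give methyl (1R*,3S*,4aS*,8aS*)-5,5,8a-trimethyl-2-methylidene-3-(triethylsilyloxy)decahydronaphthalene-1-carboxylate F1. TBAF in THF then frees 16.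

2. Step 7. The two diastereomeric camphanates may co-elute or co-crystallise, so that no enantiomer separation is achieved. The fallback sets out from 16 and comes back at 19. The enantiomers of 16 are separated by preparative HPLC on a chiral stationary phase (cellulose tris(3,5-dimethylphenylcarbamate)). The (1R,3S,4aS,8aS) enantiomer is converted with methyl chloroformate and pyridine into methyl (1R,3S,4aS,8aS)-3-(methoxycarbonyloxy)-5,5,8a-trimethyl-2-methylidenedecahydronaphthalene-1-carboxylate F2, which under the palladium/formate conditions of step 8 should give 19.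

3. Step 14. Hydride delivery to the C11 ketone may show poor facial selectivity. Before or during the reduction, the β,γ-unsaturated keto ester 27 may also suffer migration of the C13 methylidene into conjugation or lactonisation of the product alkoxide. The fallback sets out from 21 (with reagent 24) and comes back at 28, so that ketone 27 is never formed. Compound 24 is converted by copper-catalysed borylation (B2pin2, CuCl, KOAc, DMF) into prop-2-enyl 2-[(4,4,5,5-tetramethyl-1,3,2-dioxaborolan-2-yl)methyl]prop-2-enoate F3. Allylboration of 21 with F3 under a BINOL-derived chiral phosphoric acid (TRIP, 5 mol %, toluene, −30 °C; catalyst enantiomer chosen for delivery to the face that gives 11R) should set C11 under catalyst control and give 28 directly.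

Further compounds
F1 | step 6 | methyl (1R*,3S*,4aS*,8aS*)-5,5,8a-trimethyl-2-methylidene-3-(triethylsilyloxy)decahydronaphthalene-1-carboxylate (racemic) | C=C1[C@@H](O[Si](CC)(CC)CC)C[C@H]2C(C)(C)CCC[C@]2(C)[C@H]1C(=O)OC
F2 | step 7 | methyl (1R,3S,4aS,8aS)-3-(methoxycarbonyloxy)-5,5,8a-trimethyl-2-methylidenedecahydronaphthalene-1-carboxylate | C=C1[C@@H](OC(=O)OC)C[C@H]2C(C)(C)CCC[C@]2(C)[C@H]1C(=O)OC
F3 | step 14 | prop-2-enyl 2-[(4,4,5,5-tetramethyl-1,3,2-dioxaborolan-2-yl)methyl]prop-2-enoate | C=CCOC(=O)C(=C)CB1OC(C)(C)C(C)(C)O1
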